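## Structural features

- The target is an achiral chain of six benzene rings (A to F) joined by five diaryl ether oxygens and carrying sixteen free hydroxyls. It has no stereocentre, so no two stereocentres stand next to each other and nothing has to be controlled on that count.
- Ring A is a 2,4,6-trihydroxyphenyl ether and ring F a 3,4,5-trihydroxyphenyl ether. Rings C and E are 3,5-dihydroxy-1,4-phenylenedioxy units. Rings B and D are 3,4,5-trihydroxy rings with their two ether oxygens on adjacent carbons (B1/B2 and D1/D2).
- Every ether bond has one terminus flanked by two ortho oxygen substituents (A1, B2, C4, D2, E4). In A1–O–B1 and C4–O–D1 the other terminus also has an ortho aryloxy neighbour, so these two bonds are the most crowded.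
- The free polyphenol (pyrogallol and hydroxyquinol units) is oxidised very easily by air in neutral or basic solution. All hydroxyls must therefore stay masked until the end, and the unmasking must be acidic and non-oxidising.
- The real difficulty is making crowded, electron-rich diaryl ethers regioselectively, twice on neighbouring carbons of the same ring.
- The key step uses the fact that in ring B the ether carbons B1 and B2 are each para to a hydroxyl-bearing carbon (B4 and B5). At the ortho-quinone level with carbonyls at B4 and B5, B1 and B2 become the β-carbons of two enones, B3 carries the third oxygen as methoxy and B6 carries a removable bromine. Ring D has the same pattern (D1, D2 against D4, D5).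

## Logic of the disconnections

**19 back to 18.** Fourteen O–CH3 bonds are added in the retro sense. Methyl ethers are the only masks that survive phenoxides, a quinone, dithionite and hydrogenation; B4–OH and B5–OH stay free because they come from quinone carbonyls. The forward step must cleave fourteen aryl methyl ethers without touching five diaryl ethers.

**18 back to 16.** B6–H becomes B6–Br and the B4/B5 diol becomes a diketone. There is no gain in size, but ring B changes from an electron-rich arene into an electrophile at B1 and B2. The forward step must reduce the quinone and remove the bromine, ideally in one operation.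

**16 back to 3, 14 and 13.** The B1–O and B2–O bonds are cut on the ring-B side, leaving the oxygens on A1 and C1. Both crowded ethers of ring B are then made on an electron-poor ring, and the hexamer falls into pieces of one, one and four rings. The forward step needs a fixed order of attack (hindered oxygen to B1, unhindered oxygen to B2) and substitution faster than electron transfer.

**13 back to 12 and 10.** In 13, D6–H is replaced by bromine and the C1 hydroxyl by a benzyl ether (12), so that one hydrogenolysis removes both. 12 is then taken back to 10 by removing the D4 and D5 methyl groups and raising ring D to the quinone level. Ring D is thus treated exactly like ring B.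

**10 back to 3, 5 and 8.** D1–O and D2–O are cut on the ring-D side. The reasoning and the demands are those of the cut of 16. This earlier use of the same reaction on small pieces also serves as its test.

**8 back to 7, then 5 and 6.** The F1–O bond is cut with the oxygen left on E4. F1 is the only ether carbon of the molecule with no ortho substituent, so an aryl iodide there is an ordinary copper-coupling partner. The forward step must tolerate a phenoxide flanked by two methoxy groups. 5 serves twice, as ring E here and as ring C in 10.

**5 back to 4; 3 back to 2 and 1.** One O–benzyl bond is cut in 5; the forward step must distinguish the two hydroxyls of 4. In 3 the oxidation level and three C–Br bonds are removed, leading to a purchasable catechol.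

## Other disconnections considered

**Alternative 1:** ring F is built by a chromium carbene benzannulation.
- Cut: F1–F2, F3–F4 and F4–F5.
- Forward key step: a Dötz benzannulation of the pentacarbonylchromium aryloxy(2-ethoxyvinyl)carbene A1 (carbene carbon = F1, carrying the ring-E oxygen) with ethoxyacetylene A2 and one carbonyl ligand of A1 (= F4). It should give the E–F dimer A3, a 4-aryloxy-2,6-diethoxyphenol.
- In favour: the 1,3,4,5-oxygen pattern of ring F appears in one step, with the regiochemistry set by the alkyne; the step is neutral and redox-free.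
- Against: an aryloxy group on a chromium carbene carbon is a good leaving group, so A1 is far less robust than an alkoxycarbene. A1 must still be made from the hindered E4 phenol, so the crowding is moved and not removed. Alkoxyalkynes tend to give cyclobutenones and two-alkyne products in this reaction. Zerovalent chromium carbonyl is used stoichiometrically.
- Comparison on structure: E4–O–F1 is the easiest ether of the molecule (step 4 makes it in one copper coupling), and rings B and D with their vicinal ethers are left untouched.
- Comparison on mechanism: the alternative is the better, since it has no electron-transfer risk of the kind that step 9 carries.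
- Comparison on handling: A3 carries the same benzyl mask at E1 as 7 and could enter the route at that point; here it is the equal.
- Comparison on step economy: it is worse, with several steps to A1 against one step to 7.

**Alternative 2:** ring E is built by a double Claisen (3+3) cyclisation.
- Cut: E2–E3 and E5–E6.
- Forward key step: the dimethyl 3-aryloxyglutaconate A4, carrying rings A to D on its enol ether oxygen, is C-acylated twice by (3,4,5-trimethoxyphenoxy)malonyl dichloride A5. The second acylation closes the ring and enolisation aromatises it to the hexamer A6, with E3/E5 hydroxyls and E2/E6 methyl esters.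
- In favour: both ether oxygens of ring E (E1–O and E4–O) are in place before the ring exists, so no C–O bond is made at crowded E4. The union of four rings with one is late and convergent.
- Against: A4 already contains rings B and D, so the vicinal ethers must be solved upstream by some other means. Aryloxymalonyl dichlorides lose HCl to chlorocarbonyl ketenes, and O-acylation with pyranone formation competes with double C-acylation. Two ester groups must afterwards be hydrolysed and decarboxylated.
- Comparison on structure: the alternative synthesises a ring that the chosen plan takes ready-made from 4.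
- Comparison on mechanism: it is the equal or the better, being polar and redox-neutral with no oxidant next to electron-rich phenoxides. The decarboxylation of the 2,6-dioxygenated acids should be easy, so that part is the equal.
- Comparison on step economy: it is worse, because A4 costs at least as much as 13 and two to three steps follow A6.

**Alternative 3:** ring C is built by a Danheiser benzannulation between two halves.
- Cut: C2–C3 and C6–C1.
- Forward key step: heating the 4-aryloxy-3-ethoxycyclobutenone A7 (rings D to F, racemic at its sp3 carbon) with the aryl ethynyl ether A8 (rings A and B). The cascade is four-electron ring opening to a vinylketene, [2+2] addition to the ynol ether, a second ring opening and six-electron closure. It should give the hexamer A9 with C3–OH and C5–OEt.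
- In favour: it is the most convergent of all, joining three rings with two. Both ring-C oxygens are carried in, and the regiochemistry follows from the polarity of the ketene–ynol ether addition.
- Against: A8 is an ynol ether of a very electron-rich, doubly ortho-substituted phenol; it is hard to make and prone to hydration and polymerisation. The large vinylketene from A7 can dimerise at the temperature needed. Rings B (in A8) and D (in A7) must first be made by some other method, for example the quinone chemistry of steps 6 and 9.
- Comparison on structure: it solves the union of the halves but not the crowded rings.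
- Comparison on mechanism: it is the better on risk of redox side reactions, being reagent-free and pericyclic.
- Comparison on endgame: it is the better by one step, since A9 is already aromatic and needs only global dealkylation.
- Comparison on convergence: it is the better, three plus two rings against one plus one plus four.
- Comparison on step economy: overall probably worse, because A7 and A8 each need ring construction plus several functional group steps.

Key step: step 9

Remark on the chemistry (assumption): the target has no stereogenic element, so all structures are written without stereodescriptors. Quinone 3 is numbered C1(=O), C2(=O), C3(OMe), C4–C6(Br). C5, C4, C3, C2, C1 and C6 become B1, B2, B3, B4, B5 and B6 in step 9, and D1 to D6 in the same way in step 6. Compounds 1, 4, 6 and 14 are taken as purchasable.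

## Route

Step 1
Reactants: 1 3-methoxycatechol
Product: 2 4,5,6-tribromo-3-methoxycatechol
Conditions: Br2 (3.1 equiv), AcOH, 0 °C to rt
Reagents that add atoms: bromine, BrBr
Why: Electrophilic aromatic bromination; all three free positions are activated by OH or OMe, as in the classical perbromination of catechol.

Step 2
Reactants: 2 4,5,6-tribromo-3-methoxycatechol
Product: 3 4,5,6-tribromo-3-methoxy-1,2-benzoquinone
Conditions: NaIO4, CH2Cl2/H2O, 0 °C
Reagents that add atoms: none
Why: Periodate oxidation of a catechol to the ortho-quinone; the halogens should make the quinone stable enough to isolate, dry and store cold in the dark.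

Step 3
Reactants: 4 2,6-dimethoxyhydroquinone
Product: 5 4-benzyloxy-2,6-dimethoxyphenol
Conditions: BnBr (1.0 equiv), K2CO3 (1.0 equiv), DMF, 0 °C to rt, Ar
Reagents that add atoms: benzyl bromide, BrCc1ccccc1
Why: Williamson etherification; the 4-OH is the more acidic and the unhindered hydroxyl, so one equivalent of base and halide should leave the OH between the two methoxy groups free.

Step 4
Reactants: 5 4-benzyloxy-2,6-dimethoxyphenol; 6 5-iodo-1,2,3-trimethoxybenzene
Product: 7 5-benzyloxy-1,3-dimethoxy-2-(3,4,5-trimethoxyphenoxy)benzene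
Conditions: CuI (10 mol%), picolinic acid (20 mol%), K3PO4, DMSO, 90 °C, Ar
Reagents that add atoms: none
Why: Ullmann diaryl ether synthesis with monovalent copper and picolinic acid, a system that accepts 2,6-disubstituted phenols; the iodide 6 has no ortho substituent, and this step forms E4–O–F1.

Step 5
Reactants: 7 5-benzyloxy-1,3-dimethoxy-2-(3,4,5-trimethoxyphenoxy)benzene
Product: 8 3,5-dimethoxy-4-(3,4,5-trimethoxyphenoxy)phenol
Conditions: H2 (1 atm), 10% Pd/C, EtOAc/MeOH, rt
Reagents that add atoms: none
Why: Hydrogenolysis of a benzyl aryl ether; methyl and diaryl ethers are inert under these conditions.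

Step 6
Reactants: 3 4,5,6-tribromo-3-methoxy-1,2-benzoquinone; 5 4-benzyloxy-2,6-dimethoxyphenol; 8 3,5-dimethoxy-4-(3,4,5-trimethoxyphenoxy)phenol
Product: 10 5-(4-benzyloxy-2,6-dimethoxyphenoxy)-6-bromo-4-[3,5-dimethoxy-4-(3,4,5-trimethoxyphenoxy)phenoxy]-3-methoxy-1,2-benzoquinone, via 5-aryloxy-4,6-dibromoquinone 9 (not isolated)
Conditions: 5, NaH (1.0 equiv), THF, 0 °C, added to 3, THF, −78 °C; then 8, NaH (1.0 equiv), THF, −78 to −20 °C; dark, Ar
Reagents that add atoms: none
Why: Proposed new method: each sodium phenoxide adds to a bromine-bearing β-carbon of the ortho-quinone (a vinylogous acyl bromide) and bromide leaves; the hindered phenoxide of 5 should take C5 (future D1), the β-carbon not enriched by the C3 methoxy group, and the vinylogous ester so formed leaves C4 (future D2) to the unhindered phenoxide of 8. The closest known reaction type is aryloxy-dehalogenation of chloranil, ortho-chloranil and 2,3-dichloro-1,4-naphthoquinone by phenoxides.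

Step 7
Reactants: 10 5-(4-benzyloxy-2,6-dimethoxyphenoxy)-6-bromo-4-[3,5-dimethoxy-4-(3,4,5-trimethoxyphenoxy)phenoxy]-3-methoxy-1,2-benzoquinone
Product: 12 1-(4-benzyloxy-2,6-dimethoxyphenoxy)-6-bromo-2-[3,5-dimethoxy-4-(3,4,5-trimethoxyphenoxy)phenoxy]-3,4,5-trimethoxybenzene, via bromocatechol 11 (not isolated)
Conditions: Na2S2O4, Bu4NBr (cat.), THF/H2O, 0 °C; then KOH aq, Me2SO4, rt, Ar
Reagents that add atoms: dimethyl sulfate, COS(=O)(=O)OC
Why: One-pot reductive methylation of a quinone (dithionite reduction, then Williamson O-methylation of the catecholate under phase transfer); the air-sensitive catechol is never isolated.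

Step 8
Reactants: 12 1-(4-benzyloxy-2,6-dimethoxyphenoxy)-6-bromo-2-[3,5-dimethoxy-4-(3,4,5-trimethoxyphenoxy)phenoxy]-3,4,5-trimethoxybenzene
Product: 13 4-{2-[3,5-dimethoxy-4-(3,4,5-trimethoxyphenoxy)phenoxy]-3,4,5-trimethoxyphenoxy}-3,5-dimethoxyphenol
Conditions: H2 (1–3 atm), 10% Pd/C, NaOAc, EtOAc/MeOH, rt
Reagents that add atoms: none
Why: Catalytic hydrogenolysis cleaves the aryl C–Br bond (acetate takes up HBr) and the benzyl ether side by side in one flask, freeing the C1 hydroxyl.

Step 9
Reactants: 3 4,5,6-tribromo-3-methoxy-1,2-benzoquinone; 14 2,4,6-trimethoxyphenol; 13 4-{2-[3,5-dimethoxy-4-(3,4,5-trimethoxyphenoxy)phenoxy]-3,4,5-trimethoxyphenoxy}-3,5-dimethoxyphenol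
Product: 16 6-bromo-4-[4-{2-[3,5-dimethoxy-4-(3,4,5-trimethoxyphenoxy)phenoxy]-3,4,5-trimethoxyphenoxy}-3,5-dimethoxyphenoxy]-3-methoxy-5-(2,4,6-trimethoxyphenoxy)-1,2-benzoquinone, via 5-aryloxy-4,6-dibromoquinone 15 (not isolated)
Conditions: 14, NaH (1.0 equiv), THF, 0 °C, added to 3, THF, −78 °C; then 13, NaH (1.0 equiv), THF, −78 to −20 °C; dark, Ar
Reagents that add atoms: none
Why: Proposed new method: the sodium phenoxide of 14 adds to C5 of 3 (future B1), a bromine-bearing β-carbon of the C1 enone, and the bromo enolate expels bromide to restore the quinone as 15; the sodium phenoxide of 13 then does the same at C4 (future B2), the β-carbon of the C2 enone, giving 16 by two vinylogous acyl substitutions in one flask. The closest known reaction type is aryloxy-dehalogenation of chloranil, ortho-chloranil and 2,3-dichloro-1,4-naphthoquinone by phenoxides; new here are the unsymmetrical tribromo(methoxy) ortho-quinone, two different phenoxides in a fixed order and the very electron-rich, hindered partners. No ring is closed and no stereocentre is formed. The order of attack should follow from the α-substituents: the C3 methoxy group pushes electron density onto C4 and attack there would give an electron-rich α-alkoxy enolate, whereas attack at C5 gives an enolate stabilised by the C6 bromine, in line with the general preference of 3-alkoxy ortho-quinones for conjugate addition at C5. Once the aryloxy group sits on C5 it turns the C1 enone into a vinylogous ester and enriches C6, so the second phenoxide is left with C4, and this crowded carbon (between OMe and OAr) is matched with the unhindered C1 phenoxide of 13. The C6 bromine is a doubly deactivated α-position and should stay, where it also blocks conjugate addition; displacement of the C3 methoxy or of the first aryloxy group is disfavoured because bromide is by far the best leaving group. The second need is that polar addition outruns single-electron transfer from the phenoxides to the oxidising quinone; no substrate feature secures this, so it rests on inverse addition of exactly one equivalent of preformed phenoxide at −78 °C with exclusion of light and oxygen, and it remains the open point.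

Step 10
Reactants: 16 6-bromo-4-[4-{2-[3,5-dimethoxy-4-(3,4,5-trimethoxyphenoxy)phenoxy]-3,4,5-trimethoxyphenoxy}-3,5-dimethoxyphenoxy]-3-methoxy-5-(2,4,6-trimethoxyphenoxy)-1,2-benzoquinone
Product: 18 4-[4-{2-[3,5-dimethoxy-4-(3,4,5-trimethoxyphenoxy)phenoxy]-3,4,5-trimethoxyphenoxy}-3,5-dimethoxyphenoxy]-3-methoxy-5-(2,4,6-trimethoxyphenoxy)benzene-1,2-diol, via bromocatechol 17 (not isolated)
Conditions: H2 (1–3 atm), 10% Pd/C, NaOAc, EtOAc/MeOH, rt; filtered under Ar
Reagents that add atoms: none
Why: Catalytic hydrogenation reduces the ortho-quinone to the catechol and then hydrogenolyses the aryl bromide, so B4–OH, B5–OH and B6–H appear in one operation.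

Step 11
Reactants: 18 4-[4-{2-[3,5-dimethoxy-4-(3,4,5-trimethoxyphenoxy)phenoxy]-3,4,5-trimethoxyphenoxy}-3,5-dimethoxyphenoxy]-3-methoxy-5-(2,4,6-trimethoxyphenoxy)benzene-1,2-diol
Product: 19 5-(2,4,6-trihydroxyphenoxy)-4-[4-{2-[3,5-dihydroxy-4-(3,4,5-trihydroxyphenoxy)phenoxy]-3,4,5-trihydroxyphenoxy}-3,5-dihydroxyphenoxy]benzene-1,2,3-triol (CNP0218077.0)
Conditions: BBr3 (excess), CH2Cl2, −78 °C to rt; then H2O, 0 °C; degassed solvents, Ar
Reagents that add atoms: none
Why: Lewis acid cleavage of the fourteen aryl methyl ethers (bromide attacks the methyl group of each ArO(Me)–BBr3 adduct); diaryl ethers offer no carbon open to this attack and should survive, and the acidic, non-oxidising medium suits the air-sensitive polyphenol.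

## Compound list

1 | 3-methoxycatechol | COc1cccc(O)c1O | starting material
2 | 4,5,6-tribromo-3-methoxycatechol | COc1c(O)c(O)c(Br)c(Br)c1Br | intermediate
3 | 4,5,6-tribromo-3-methoxy-1,2-benzoquinone | COC1=C(Br)C(Br)=C(Br)C(=O)C1=O | intermediate
4 | 2,6-dimethoxyhydroquinone | COc1cc(O)cc(OC)c1O | starting material
5 | 4-benzyloxy-2,6-dimethoxyphenol | COc1cc(OCc2ccccc2)cc(OC)c1O | intermediate
6 | 5-iodo-1,2,3-trimethoxybenzene | COc1cc(I)cc(OC)c1OC | starting material
7 | 5-benzyloxy-1,3-dimethoxy-2-(3,4,5-trimethoxyphenoxy)benzene | COc1cc(OCc2ccccc2)cc(OC)c1Oc1cc(OC)c(OC)c(OC)c1 | intermediate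
8 | 3,5-dimethoxy-4-(3,4,5-trimethoxyphenoxy)phenol | COc1cc(O)cc(OC)c1Oc1cc(OC)c(OC)c(OC)c1 | intermediate
9 | 5-(4-benzyloxy-2,6-dimethoxyphenoxy)-4,6-dibromo-3-methoxy-1,2-benzoquinone (not isolated) | COC1=C(Br)C(Oc2c(OC)cc(OCc3ccccc3)cc2OC)=C(Br)C(=O)C1=O | intermediate
10 | 5-(4-benzyloxy-2,6-dimethoxyphenoxy)-6-bromo-4-[3,5-dimethoxy-4-(3,4,5-trimethoxyphenoxy)phenoxy]-3-methoxy-1,2-benzoquinone | COC1=C(Oc2cc(OC)c(Oc3cc(OC)c(OC)c(OC)c3)c(OC)c2)C(Oc2c(OC)cc(OCc3ccccc3)cc2OC)=C(Br)C(=O)C1=O | intermediate
11 | 5-(4-benzyloxy-2,6-dimethoxyphenoxy)-6-bromo-4-[3,5-dimethoxy-4-(3,4,5-trimethoxyphenoxy)phenoxy]-3-methoxybenzene-1,2-diol (not isolated) | COc1c(O)c(O)c(Br)c(Oc2c(OC)cc(OCc3ccccc3)cc2OC)c1Oc1cc(OC)c(Oc2cc(OC)c(OC)c(OC)c2)c(OC)c1 | intermediate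
12 | 1-(4-benzyloxy-2,6-dimethoxyphenoxy)-6-bromo-2-[3,5-dimethoxy-4-(3,4,5-trimethoxyphenoxy)phenoxy]-3,4,5-trimethoxybenzene | COc1c(OC)c(OC)c(Br)c(Oc2c(OC)cc(OCc3ccccc3)cc2OC)c1Oc1cc(OC)c(Oc2cc(OC)c(OC)c(OC)c2)c(OC)c1 | intermediate
13 | 4-{2-[3,5-dimethoxy-4-(3,4,5-trimethoxyphenoxy)phenoxy]-3,4,5-trimethoxyphenoxy}-3,5-dimethoxyphenol (C–D–E–F phenol) | Oc1cc(OC)c(Oc2cc(OC)c(OC)c(OC)c2Oc2cc(OC)c(Oc3cc(OC)c(OC)c(OC)c3)c(OC)c2)c(OC)c1 | intermediate
14 | 2,4,6-trimethoxyphenol | COc1cc(OC)c(O)c(OC)c1 | starting material
15 | 4,6-dibromo-3-methoxy-5-(2,4,6-trimethoxyphenoxy)-1,2-benzoquinone (not isolated) | COC1=C(Br)C(Oc2c(OC)cc(OC)cc2OC)=C(Br)C(=O)C1=O | intermediate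
16 | hexamer with ring B as 6-bromo-3-methoxy-1,2-benzoquinone, ring A oxygen on C5 and ring C oxygen on C4 | COC1=C(Oc2cc(OC)c(Oc3cc(OC)c(OC)c(OC)c3Oc3cc(OC)c(Oc4cc(OC)c(OC)c(OC)c4)c(OC)c3)c(OC)c2)C(Oc2c(OC)cc(OC)cc2OC)=C(Br)C(=O)C1=O | intermediate
17 | hexamer with ring B as 6-bromo-3-methoxycatechol (not isolated) | COc1c(O)c(O)c(Br)c(Oc2c(OC)cc(OC)cc2OC)c1Oc1cc(OC)c(Oc2cc(OC)c(OC)c(OC)c2Oc2cc(OC)c(Oc3cc(OC)c(OC)c(OC)c3)c(OC)c2)c(OC)c1 | intermediate
18 | hexamer with ring B as 3-methoxycatechol (B4 and B5 hydroxyls free, fourteen methyl ethers) | COc1c(O)c(O)cc(Oc2c(OC)cc(OC)cc2OC)c1Oc1cc(OC)c(Oc2cc(OC)c(OC)c(OC)c2Oc2cc(OC)c(Oc3cc(OC)c(OC)c(OC)c3)c(OC)c2)c(OC)c1 | intermediate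
19 | CNP0218077.0, the free hexadecahydroxy hexamer | Oc1cc(O)c(Oc2cc(O)c(O)c(O)c2Oc2cc(O)c(Oc3cc(O)c(O)c(O)c3Oc3cc(O)c(Oc4cc(O)c(O)c(O)c4)c(O)c3)c(O)c2)c(O)c1 | target

## Step count and risks

Total step count: 11. Longest linear sequence: 9 steps (steps 3 to 11, from 4). Steps 1 and 2 form a side branch whose product 3 enters at steps 6 and 9.

**Step 9 (key step, proposed new method).**
- What may go wrong: single-electron transfer from the phenoxide to the quinone may take over from addition–elimination, giving reduction of the quinone and oxidative coupling of the phenol. Less likely, the two oxygens may arrive in the reverse order or the first aryloxy group may be exchanged, so that the two ethers end up interchanged.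
- Fallback (known chemistry, setting out from 14 and 13 and coming back at 19): ring B is brought in as an aryl iodide and both ethers are made by metal-catalysed couplings.
  - 2,3,4-Trimethoxyphenol F1 is iodinated ortho to the hydroxyl (NIS, MeCN) to 6-iodo-2,3,4-trimethoxyphenol F2.
  - F2 is protected (MOMCl, i-Pr2NEt) as 1-iodo-3,4,5-trimethoxy-2-(methoxymethoxy)benzene F3.
  - Ullmann coupling of F3 with 14 (CuI, picolinic acid, K3PO4, DMSO, 100 °C) forms B1–O–A1 and gives 1,2,3-trimethoxy-4-(methoxymethoxy)-5-(2,4,6-trimethoxyphenoxy)benzene F4.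
  - HCl in MeOH frees the B2 hydroxyl to give 2,3,4-trimethoxy-6-(2,4,6-trimethoxyphenoxy)phenol F5.
  - 13 is converted (Tf2O, pyridine) into the C–D–E–F aryl triflate F6.
  - Palladium-catalysed diaryl ether coupling of F5 with F6 (Pd(OAc)2, t-BuXPhos, K3PO4, toluene, 100 °C) forms B2–O–C1 and gives the hexadecamethyl ether of the target F7.
  - BBr3 under the conditions of step 11 takes F7 to 19.

**Step 6 (proposed new method).**
- What may go wrong: the same two processes as in step 9, electron transfer in place of substitution and loss of the order of attack. Here they can be studied on small molecules before 13 is committed.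
- Fallback (known chemistry, setting out from 5 and 8 and coming back at 13):
  - The iodide F3 of the fallback to step 9 is coupled with 5 under the same Ullmann conditions to give 1-(4-benzyloxy-2,6-dimethoxyphenoxy)-3,4,5-trimethoxy-2-(methoxymethoxy)benzene F8.
  - HCl in MeOH gives 6-(4-benzyloxy-2,6-dimethoxyphenoxy)-2,3,4-trimethoxyphenol F9.
  - 8 is converted (Tf2O, pyridine) into 3,5-dimethoxy-4-(3,4,5-trimethoxyphenoxy)phenyl triflate F10.
  - Palladium-catalysed coupling of F9 with F10 (Pd(OAc)2, t-BuXPhos, K3PO4, toluene, 100 °C) gives the bromine-free benzyl ether of the tetramer F11.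
  - Hydrogenolysis (H2, Pd/C) takes F11 to 13.

**Step 4.**
- What may go wrong: C–O bond formation at the doubly ortho-substituted phenoxide may be slow, so that protodeiodination of 6 and oxidative degradation of the electron-rich phenoxide compete.
- Fallback (setting out from 6 and 5 and coming back at 7): metal-free arylation through trivalent iodine. 6 is oxidised (mCPBA, TsOH·H2O, CH2Cl2) and trapped with 1,3,5-trimethoxybenzene to give (2,4,6-trimethoxyphenyl)(3,4,5-trimethoxyphenyl)iodonium tosylate F12. The potassium salt of 5 (t-BuOK, THF, rt) should take over the less electron-rich 3,4,5-trimethoxyphenyl group by ligand coupling, giving 7.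

**Step 7.**
- What may go wrong: water, hydroxide or sulfite may attack the aryloxy-bearing carbons of the quinone before reduction is complete (loss of an aryloxy group, sulfonation), or the catecholate may re-oxidise before both oxygens are methylated.
- Fallback (setting out from 10 and coming back at 12): non-aqueous reductive acetylation (Zn, Ac2O, NaOAc, rt) gives the ring-D catechol diacetate F13. Deacetylation and methylation in one flask (Cs2CO3, MeI, MeOH/DMF, degassed, rt) then gives 12.

**Step 11.**
- What may go wrong: cleavage may stay incomplete as partly demethylated aryloxyboron species precipitate, and the free polyphenol may degrade oxidatively during work-up and purification.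
- Fallback (setting out from 18 and coming back at 19): the crude product of the BBr3 treatment is peracetylated (Ac2O, pyridine) to the hexadecaacetate of the target F14. This stable compound is purified on silica, and partly methylated acetates are separated and resubmitted. Acid methanolysis (HCl from AcCl in degassed MeOH, 0 °C to rt) then releases 19 without a phenolate stage.

## Further compounds

F1 | step 9 | 2,3,4-trimethoxyphenol | COc1ccc(O)c(OC)c1OC
F2 | step 9 | 6-iodo-2,3,4-trimethoxyphenol | COc1cc(I)c(O)c(OC)c1OC
F3 | step 9 | 1-iodo-3,4,5-trimethoxy-2-(methoxymethoxy)benzene | COCOc1c(I)cc(OC)c(OC)c1OC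
F4 | step 9 | 1,2,3-trimethoxy-4-(methoxymethoxy)-5-(2,4,6-trimethoxyphenoxy)benzene | COCOc1c(Oc2c(OC)cc(OC)cc2OC)cc(OC)c(OC)c1OC
F5 | step 9 | 2,3,4-trimethoxy-6-(2,4,6-trimethoxyphenoxy)phenol | COc1cc(OC)c(Oc2cc(OC)c(OC)c(OC)c2O)c(OC)c1
F6 | step 9 | triflate of the C–D–E–F phenol 13 | O=S(=O)(Oc1cc(OC)c(Oc2cc(OC)c(OC)c(OC)c2Oc2cc(OC)c(Oc3cc(OC)c(OC)c(OC)c3)c(OC)c2)c(OC)c1)C(F)(F)F
F7 | step 9 | hexadecamethyl ether of the target | COc1cc(OC)c(Oc2cc(OC)c(OC)c(OC)c2Oc2cc(OC)c(Oc3cc(OC)c(OC)c(OC)c3Oc3cc(OC)c(Oc4cc(OC)c(OC)c(OC)c4)c(OC)c3)c(OC)c2)c(OC)c1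
F8 | step 6 | 1-(4-benzyloxy-2,6-dimethoxyphenoxy)-3,4,5-trimethoxy-2-(methoxymethoxy)benzene | COCOc1c(Oc2c(OC)cc(OCc3ccccc3)cc2OC)cc(OC)c(OC)c1OC
F9 | step 6 | 6-(4-benzyloxy-2,6-dimethoxyphenoxy)-2,3,4-trimethoxyphenol | COc1cc(OCc2ccccc2)cc(OC)c1Oc1cc(OC)c(OC)c(OC)c1O
F10 | step 6 | 3,5-dimethoxy-4-(3,4,5-trimethoxyphenoxy)phenyl trifluoromethanesulfonate | COc1cc(OS(=O)(=O)C(F)(F)F)cc(OC)c1Oc1cc(OC)c(OC)c(OC)c1
F11 | step 6 | bromine-free benzyl ether of the C–D–E–F tetramer | COc1cc(OCc2ccccc2)cc(OC)c1Oc1cc(OC)c(OC)c(OC)c1Oc1cc(OC)c(Oc2cc(OC)c(OC)c(OC)c2)c(OC)c1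
F12 | step 4 | (2,4,6-trimethoxyphenyl)(3,4,5-trimethoxyphenyl)iodonium tosylate | COc1cc(OC)c([I+]c2cc(OC)c(OC)c(OC)c2)c(OC)c1.Cc1ccc(S(=O)(=O)[O-])cc1
F13 | step 7 | ring-D catechol diacetate of 11 | COc1c(OC(C)=O)c(OC(C)=O)c(Br)c(Oc2c(OC)cc(OCc3ccccc3)cc2OC)c1Oc1cc(OC)c(Oc2cc(OC)c(OC)c(OC)c2)c(OC)c1
F14 | step 11 | hexadecaacetate of the target | CC(=O)Oc1cc(OC(C)=O)c(Oc2cc(OC(C)=O)c(OC(C)=O)c(OC(C)=O)c2Oc2cc(OC(C)=O)c(Oc3cc(OC(C)=O)c(OC(C)=O)c(OC(C)=O)c3Oc3cc(OC(C)=O)c(Oc4cc(OC(C)=O)c(OC(C)=O)c(OC(C)=O)c4)c(OC(C)=O)c3)c(OC(C)=O)c2)c(OC(C)=O)c1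
A1 | alternative 1 | pentacarbonyl[(4-benzyloxy-2,6-dimethoxyphenoxy)((E)-2-ethoxyvinyl)carbene]chromium | O=C=[Cr](=C=O)(=C=O)(=C=O)(=C=O)=C(/C=C/OCC)Oc1c(OC)cc(OCc2ccccc2)cc1OC
A2 | alternative 1 | ethoxyacetylene | CCOC#C
A3 | alternative 1 | 4-(4-benzyloxy-2,6-dimethoxyphenoxy)-2,6-diethoxyphenol | CCOc1cc(Oc2c(OC)cc(OCc3ccccc3)cc2OC)cc(OCC)c1O
A4 | alternative 2 | dimethyl (E)-3-aryloxyglutaconate carrying rings A to D | COC(=O)C/C(Oc1c(OC)c(OC)c(OC)cc1Oc1c(OC)cc(Oc2c(OC)c(OC)c(OC)cc2Oc2c(OC)cc(OC)cc2OC)cc1OC)=C\C(=O)OC
A5 | alternative 2 | (3,4,5-trimethoxyphenoxy)malonyl dichloride | O=C(Cl)C(Oc1cc(OC)c(OC)c(OC)c1)C(=O)Cl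
A6 | alternative 2 | protected hexamer with ring E as a 3,5-dihydroxy-2,6-bis(methoxycarbonyl) ring | COC(=O)c1c(O)c(Oc2cc(OC)c(OC)c(OC)c2)c(O)c(C(=O)OC)c1Oc1c(OC)c(OC)c(OC)cc1Oc1c(OC)cc(Oc2c(OC)c(OC)c(OC)cc2Oc2c(OC)cc(OC)cc2OC)cc1OC
A7 | alternative 3 | racemic 4-aryloxy-3-ethoxycyclobut-2-en-1-one carrying rings D to F | CCOC1=CC(=O)C1Oc1cc(OC)c(OC)c(OC)c1Oc1cc(OC)c(Oc2cc(OC)c(OC)c(OC)c2)c(OC)c1
A8 | alternative 3 | ethynyl ether of the A–B phenol | C#COc1c(OC)c(OC)c(OC)cc1Oc1c(OC)cc(OC)cc1OC
A9 | alternative 3 | protected hexamer with free C3 hydroxyl and C5 ethoxy group on ring C | COc1cc(OC)c(Oc2cc(OC)c(OC)c(OC)c2Oc2cc(O)c(Oc3cc(OC)c(OC)c(OC)c3Oc3cc(OC)c(Oc4cc(OC)c(OC)c(OC)c4)c(OC)c3)c(OCC)c2)c(OC)c1
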